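## Plan

1. Enabling feature: on ring A the formyl carbon (on C3) and the hydroxyl oxygen (on C4) sit on neighbouring ring carbons, and C3 has the C2 oxygen on its other side. A C3–C4 aryne can take this O/CH pair from the C=O bond of a formamide, and the C2 oxygen fixes the orientation.
2. Retrosynthetic cuts, in order: the C2 O-protecting group; C3–CHO together with C4–O (aryne + DMF); the C4 O–Tf bond; 2'-O–CH3; the depside bond C(=O)–O4'; ring A C1–CO2H; ring A C3–Si.
3. Forward: neither benzene ring is built. Orcinol becomes ring A and atraric acid becomes ring B. Orcinol bis-MOM ether is silylated, carboxylated, joined to O4' of atraric acid and methylated at O2'.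
4. The depside is then adjusted to the 2-OMOM/3-TMS/4-OTf pattern. The aryne step on the complete depside and removal of the last acetal finish the route.
5. Stereochemistry: the target has no stereocentre and no stereogenic double bond, so all control needed is regiochemical.

Key step: step 9

Remark on numbering: ring A is the acyl ring (C1 depside carbonyl, C2 OH, C3 CHO, C4 OH, C5 H, C6 CH3). Ring B is the phenol ring with primed locants (C1' CO2Me, C2' OMe, C3' CH3, C4' O-acyl, C5' H, C6' CH3). Orcinol, atraric acid and DMF are taken as commercial.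

## Route

Step 1
Reactants: 1 orcinol
Product: 2 1,3-bis(methoxymethoxy)-5-methylbenzene
Conditions: MOMCl (2.5 equiv), iPr2NEt (3 equiv), CH2Cl2, 0 °C to rt
Reagents that add atoms: chloromethyl methyl ether, COCCl
Why: Williamson-type O-alkylation of both phenols with the reactive α-chloro ether is routine and installs the two acetal groups that direct both later metalations.

Step 2
Reactants: 2 1,3-bis(methoxymethoxy)-5-methylbenzene
Product: 4 [2,6-bis(methoxymethoxy)-4-methylphenyl]trimethylsilane, via aryllithium 3 (not isolated)
Conditions: n-BuLi (1.1 equiv), THF, 0 °C; TMSCl (1.3 equiv), −78 °C to rt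
Reagents that add atoms: chlorotrimethylsilane, C[Si](C)(C)Cl; n-butyllithium, [Li]CCCC (lithium of 3 only)
Why: Directed ortho metalation should occur at the ring C–H flanked by both acetal oxygens, the most acidic and doubly coordinated site, and the silyl chloride quench places silicon on the future C3.

Step 3
Reactants: 4 [2,6-bis(methoxymethoxy)-4-methylphenyl]trimethylsilane
Product: 6 2,4-bis(methoxymethoxy)-6-methyl-3-(trimethylsilyl)benzoic acid, via aryllithium 5 (not isolated)
Conditions: s-BuLi (1.2 equiv), TMEDA (1.2 equiv), THF, −78 °C; CO2, −78 to 0 °C; cold 1 M HCl to pH 4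
Reagents that add atoms: carbon dioxide, O=C=O; sec-butyllithium, [Li]C(C)CC (lithium of 5 only)
Why: With the doubly activated site blocked by silicon, the two remaining ring C–H bonds are equivalent and each lies ortho to an acetal oxygen, so a second directed ortho metalation followed by carboxylation can give only one acid.

Step 4
Reactants: 6 2,4-bis(methoxymethoxy)-6-methyl-3-(trimethylsilyl)benzoic acid; 7 atraric acid (methyl 2,4-dihydroxy-3,6-dimethylbenzoate)
Product: 8 methyl 4-{[2,4-bis(methoxymethoxy)-6-methyl-3-(trimethylsilyl)benzoyl]oxy}-2-hydroxy-3,6-dimethylbenzoate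
Conditions: DCC (1.2 equiv), DMAP (0.2 equiv), CH2Cl2, 0 °C to rt
Reagents that add atoms: none
Why: In this Steglich esterification, the usual depside coupling, only the 4'-hydroxyl of 7 should be acylated, because the 2'-hydroxyl is hydrogen-bonded to the methyl ester and is wedged between that ester and the C3' methyl group.

Step 5
Reactants: 8 the 2'-hydroxy depside
Product: 9 methyl 4-{[2,4-bis(methoxymethoxy)-6-methyl-3-(trimethylsilyl)benzoyl]oxy}-2-methoxy-3,6-dimethylbenzoate
Conditions: MeI (5 equiv), K2CO3 (2 equiv), acetone, reflux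
Reagents that add atoms: iodomethane, CI
Why: In this Williamson methylation the 2'-hydroxyl is the only acidic site left, and the depside ester, ortho-substituted on both sides of its acyl carbon, should resist carbonate in dry acetone.

Step 6
Reactants: 9 the bis-MOM depside
Product: 11 methyl 4-{[2,4-dihydroxy-6-methyl-3-(trimethylsilyl)benzoyl]oxy}-2-methoxy-3,6-dimethylbenzoate, via bis(silyl ether) 10 (not isolated)
Conditions: TMSOTf (4 equiv), 2,2'-bipyridyl (6 equiv), MeCN, 0 °C to rt; then H2O, rt
Reagents that add atoms: trimethylsilyl triflate, C[Si](C)(C)OS(=O)(=O)C(F)(F)F (O-silyl groups of 10 only, lost again on hydrolysis)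
Why: This known mild acetal cleavage turns aryl methoxymethyl ethers into aryl silyl ethers under essentially non-acidic conditions before water frees the phenols, which matters because the C3–Si bond, ortho to two oxygens and para to the methyl group, would be lost by ipso-protonation in mineral acid.

Step 7
Reactants: 11 the 2,4-dihydroxy-3-silyl depside
Product: 12 methyl 4-{[2-hydroxy-6-methyl-4-(trifluoromethylsulfonyloxy)-3-(trimethylsilyl)benzoyl]oxy}-2-methoxy-3,6-dimethylbenzoate
Conditions: Tf2O (1.05 equiv), pyridine (3 equiv), CH2Cl2, −78 to 0 °C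
Reagents that add atoms: triflic anhydride, O=S(=O)(OS(=O)(=O)C(F)(F)F)C(F)(F)F
Why: In this phenol sulfonylation one equivalent of anhydride should react only at the C4 hydroxyl, as is standard for 2,4-dihydroxybenzoates, because the C2 hydroxyl is hydrogen-bonded to the depside carbonyl and sits between silicon and the ester.

Step 8
Reactants: 12 the 2-hydroxy-3-silyl-4-triflate depside
Product: 13 methyl 2-methoxy-4-{[2-(methoxymethoxy)-6-methyl-4-(trifluoromethylsulfonyloxy)-3-(trimethylsilyl)benzoyl]oxy}-3,6-dimethylbenzoate (aryne precursor)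
Conditions: MOMCl (3 equiv), iPr2NEt (4 equiv), CH2Cl2, 0 °C to rt
Reagents that add atoms: chloromethyl methyl ether, COCCl
Why: O-alkylation with the very reactive α-chloro ether under an amine base keeps the phenoxide concentration low, so acetal formation should outrun the carbon-to-oxygen silyl migration that stronger bases can trigger in a phenol of this type.

Step 9
Reactants: 13 aryne precursor; 14 N,N-dimethylformamide
Product: 18 methyl 4-{[3-formyl-4-hydroxy-2-(methoxymethoxy)-6-methylbenzoyl]oxy}-2-methoxy-3,6-dimethylbenzoate, via ring A aryne 15 (not isolated), via benzoxete 16 (not isolated), via aminomethylene dienone 17 (not isolated)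
Conditions: CsF (3 equiv), dry DMF (dilute, solvent), rt; then aq. NaH2PO4, 0 °C
Reagents that add atoms: N,N-dimethylformamide, CN(C)C=O; water, O
Why: Fluoride attacks the silicon on C3 and triflate leaves from C4, which gives the ring A C3–C4 aryne 15 under conditions that leave both esters, the aryl methyl ether and the acetal alone. The carbonyl oxygen of the solvent DMF adds to C4 and the resulting C3 carbanion closes on the iminium carbon (4-exo-trig, overall a formal [2+2] cycloaddition) to give benzoxete 16, the only ring closed in this step and a transient one. Electrocyclic opening of 16 gives the aminomethylene dienone 17 (an ortho-quinone methide), which the buffered water added at the end hydrolyses to the C3 aldehyde and the C4 phenol of 18. The closest known reaction type is the insertion of arynes into the C=O bond of formamides, which converts 3-alkoxyarynes into 6-alkoxysalicylaldehydes. The selectivity needed is regiochemical (oxygen to C4, carbon to C3) and is secured by the C2 acetal oxygen, whose inductive pull distorts the aryne so that C4 is the more electrophilic terminus and negative charge builds up at C3 beside it, while C4 is also the less crowded end, next to C5–H. No stereocentre survives (the aminal carbon of 16 is racemic and is lost on ring opening), and chemoselectivity is helped by slow aryne release from sparingly soluble CsF in a large excess of DMF, by holding water back until 13 is consumed and by a mildly acidic quench that protonates dimethylamine before it can attack the depside ester.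

Step 10
Reactants: 18 the 2-O-methoxymethyl aldehyde
Product: 19 2'-O-methylatranorin
Conditions: 2 M aq. HCl, THF, rt
Reagents that add atoms: none
Why: Acid hydrolysis of this aryl methoxymethyl acetal should be especially easy because the liberated C2 phenol is hydrogen-bonded to two flanking carbonyl groups, while the hindered depside ester, the methyl ester and the aryl methyl ether are inert to dilute acid at room temperature.

## Compound list

1 | orcinol (5-methylbenzene-1,3-diol) | Cc1cc(O)cc(O)c1 | starting material
2 | 1,3-bis(methoxymethoxy)-5-methylbenzene | COCOc1cc(C)cc(OCOC)c1 | intermediate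
3 | [2,6-bis(methoxymethoxy)-4-methylphenyl]lithium | [Li]c1c(OCOC)cc(C)cc1OCOC | intermediate
4 | [2,6-bis(methoxymethoxy)-4-methylphenyl]trimethylsilane | COCOc1cc(C)cc(OCOC)c1[Si](C)(C)C | intermediate
5 | [2,4-bis(methoxymethoxy)-6-methyl-3-(trimethylsilyl)phenyl]lithium | [Li]c1c(C)cc(OCOC)c([Si](C)(C)C)c1OCOC | intermediate
6 | 2,4-bis(methoxymethoxy)-6-methyl-3-(trimethylsilyl)benzoic acid | OC(=O)c1c(C)cc(OCOC)c([Si](C)(C)C)c1OCOC | intermediate
7 | atraric acid (methyl 2,4-dihydroxy-3,6-dimethylbenzoate) | COC(=O)c1c(C)cc(O)c(C)c1O | starting material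
8 | methyl 4-{[2,4-bis(methoxymethoxy)-6-methyl-3-(trimethylsilyl)benzoyl]oxy}-2-hydroxy-3,6-dimethylbenzoate | COCOc1cc(C)c(C(=O)Oc2cc(C)c(C(=O)OC)c(O)c2C)c(OCOC)c1[Si](C)(C)C | intermediate
9 | methyl 4-{[2,4-bis(methoxymethoxy)-6-methyl-3-(trimethylsilyl)benzoyl]oxy}-2-methoxy-3,6-dimethylbenzoate | COCOc1cc(C)c(C(=O)Oc2cc(C)c(C(=O)OC)c(OC)c2C)c(OCOC)c1[Si](C)(C)C | intermediate
10 | methyl 2-methoxy-3,6-dimethyl-4-{[6-methyl-3-(trimethylsilyl)-2,4-bis(trimethylsilyloxy)benzoyl]oxy}benzoate | C[Si](C)(C)Oc1cc(C)c(C(=O)Oc2cc(C)c(C(=O)OC)c(OC)c2C)c(O[Si](C)(C)C)c1[Si](C)(C)C | intermediate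
11 | methyl 4-{[2,4-dihydroxy-6-methyl-3-(trimethylsilyl)benzoyl]oxy}-2-methoxy-3,6-dimethylbenzoate | Oc1cc(C)c(C(=O)Oc2cc(C)c(C(=O)OC)c(OC)c2C)c(O)c1[Si](C)(C)C | intermediate
12 | methyl 4-{[2-hydroxy-6-methyl-4-(trifluoromethylsulfonyloxy)-3-(trimethylsilyl)benzoyl]oxy}-2-methoxy-3,6-dimethylbenzoate | Oc1c([Si](C)(C)C)c(OS(=O)(=O)C(F)(F)F)cc(C)c1C(=O)Oc1cc(C)c(C(=O)OC)c(OC)c1C | intermediate
13 | methyl 2-methoxy-4-{[2-(methoxymethoxy)-6-methyl-4-(trifluoromethylsulfonyloxy)-3-(trimethylsilyl)benzoyl]oxy}-3,6-dimethylbenzoate | COCOc1c([Si](C)(C)C)c(OS(=O)(=O)C(F)(F)F)cc(C)c1C(=O)Oc1cc(C)c(C(=O)OC)c(OC)c1C | intermediate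
14 | N,N-dimethylformamide | CN(C)C=O | starting material
15 | ring A C3–C4 aryne: methyl 4-{[3,4-didehydro-2-(methoxymethoxy)-6-methylbenzoyl]oxy}-2-methoxy-3,6-dimethylbenzoate | COCOC1=C(C(=O)Oc2cc(C)c(C(=O)OC)c(OC)c2C)C(C)=CC#C1 | intermediate
16 | benzoxete: ring A fused at C3–C4 to a 2-(dimethylamino)oxete, O on C4 and aminal CH on C3, racemic | COCOc1c2c(OC2N(C)C)cc(C)c1C(=O)Oc1cc(C)c(C(=O)OC)c(OC)c1C | intermediate
17 | aminomethylene dienone (ortho-quinone methide): ring A with C4=O and C3=CH–NMe2 | COCOC1=C(C(=O)Oc2cc(C)c(C(=O)OC)c(OC)c2C)C(C)=CC(=O)C1=CN(C)C | intermediate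
18 | methyl 4-{[3-formyl-4-hydroxy-2-(methoxymethoxy)-6-methylbenzoyl]oxy}-2-methoxy-3,6-dimethylbenzoate | COCOc1c(C=O)c(O)cc(C)c1C(=O)Oc1cc(C)c(C(=O)OC)c(OC)c1C | intermediate
19 | 2'-O-methylatranorin (methyl 4-[(3-formyl-2,4-dihydroxy-6-methylbenzoyl)oxy]-2-methoxy-3,6-dimethylbenzoate) | COC(=O)c1c(C)cc(OC(=O)c2c(C)cc(O)c(C=O)c2O)c(C)c1OC | target

## Step count and risks

Total step count: 10.
Longest linear sequence: 10 steps, from orcinol 1 to 19. Compounds 7 and 14 enter as bought.

**Step 9 (aryne generation and DMF insertion on the depside).**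
- What may go wrong:
  - cleavage of the depside ester by basic fluoride or by liberated dimethylamine;
  - capture of a second aryne by the dienone or by the freed phenoxide;
  - partial addition of the DMF oxygen to the wrong aryne terminus.
- Fallback, from 11 back to the route at 19: the silicon on C3 serves as an ipso-directing group for an electrophile instead of as an aryne trigger.
- Rieche formylation of 11 (Cl2CHOMe, TiCl4, CH2Cl2, −78 to 0 °C) should attack C3, which is activated by both ortho oxygens, the para methyl group and the β-silicon effect.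
- Loss of the silyl group gives the 3-[chloro(methoxy)methyl] depside F1, which aqueous work-up hydrolyses to 19. Steps 7 to 10 are then not needed.

**Step 8 (acetal formation on the hindered, hydrogen-bonded C2 phenol).**
- What may go wrong: sluggish alkylation between silicon and the ester, and premature carbon-to-oxygen silyl migration with loss of triflate once phenoxide builds up.
- Fallback, from 12 back to the route at 19: the migration itself is used as the aryne trigger, and no protecting group is put on.
- Compound 12 is stirred with K2CO3 and 18-crown-6 in dry DMF 14 at rt. The C2 phenoxide takes the silyl group from C3 (1,3-Brook shift), triflate leaves and the 2-trimethylsilyloxy aryne F2 forms.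
- DMF inserts as in step 9, by way of the silyloxy benzoxete F3, to give the silyloxy aminomethylene dienone F4. Dilute aqueous acid then hydrolyses both the enaminone and the silyl ether to 19. Steps 8 and 10 drop out.

**Step 3 (second metalation next to the methyl group).**
- What may go wrong: incomplete ring metalation at the crowded position, or competing deprotonation of the benzylic methyl group or of an acetal CH2.
- Fallback, from 2 back to the route at 5 (and so at 6): the lithiation site is fixed by halogen–metal exchange instead of by deprotonation.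
- Bromination of 2 (NBS, MeCN, 0 °C) goes para to one acetal oxygen and ortho to the methyl group and gives 1-bromo-2,4-bis(methoxymethoxy)-6-methylbenzene F5.
- Deprotonation between the two acetal oxygens with LiTMP in the presence of TMSCl (THF, −78 °C) gives [3-bromo-2,6-bis(methoxymethoxy)-4-methylphenyl]trimethylsilane F6.
- Bromine–lithium exchange (n-BuLi, THF, −78 °C) gives aryllithium 5, which is carboxylated as in step 3.

## Further compounds

F1 | step 9 | 3-[chloro(methoxy)methyl] depside (methyl 4-({3-[chloro(methoxy)methyl]-2,4-dihydroxy-6-methylbenzoyl}oxy)-2-methoxy-3,6-dimethylbenzoate) | COC(Cl)c1c(O)cc(C)c(C(=O)Oc2cc(C)c(C(=O)OC)c(OC)c2C)c1O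
F2 | step 8 | 2-trimethylsilyloxy aryne (methyl 4-{[3,4-didehydro-6-methyl-2-(trimethylsilyloxy)benzoyl]oxy}-2-methoxy-3,6-dimethylbenzoate) | C[Si](C)(C)OC1=C(C(=O)Oc2cc(C)c(C(=O)OC)c(OC)c2C)C(C)=CC#C1
F3 | step 8 | silyloxy benzoxete (ring A fused at C3–C4 to a 2-(dimethylamino)oxete, C2 OSiMe3, racemic) | C[Si](C)(C)Oc1c2c(OC2N(C)C)cc(C)c1C(=O)Oc1cc(C)c(C(=O)OC)c(OC)c1C
F4 | step 8 | silyloxy aminomethylene dienone (ring A with C4=O, C3=CH–NMe2, C2 OSiMe3) | C[Si](C)(C)OC1=C(C(=O)Oc2cc(C)c(C(=O)OC)c(OC)c2C)C(C)=CC(=O)C1=CN(C)C
F5 | step 3 | 1-bromo-2,4-bis(methoxymethoxy)-6-methylbenzene | Brc1c(C)cc(OCOC)cc1OCOC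
F6 | step 3 | [3-bromo-2,6-bis(methoxymethoxy)-4-methylphenyl]trimethylsilane | Brc1c(C)cc(OCOC)c([Si](C)(C)C)c1OCOC
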